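I began with the easy step and turned each run's flat ring percentage into a concentration.

| flask | starting material | remark | time |
|---|---|---|---|
| Thursday's | 0.025 M | run made earlier |  |
| Saturday's | 0.10 M | run made earlier |  |
| flask | 0.050 M |  | 15 d |

| run | time / d | ring / % |
|---|---|---|
| Thursday's | 0.625 | 37.1 |
| Thursday's | 1.67 | 41.2 |
| Thursday's | 3.00 | 40.9 |
| Thursday's | 5.00 | 44.0 |
| Thursday's | 6.00 | 42.3 |
| Thursday's | 10.0 | 42.7 |
| Saturday's | 0.625 | 14.9 |
| Saturday's | 1.25 | 11.6 |
| Saturday's | 2.08 | 15.8 |
| Saturday's | 3.00 | 16.2 |
| Saturday's | 5.00 | 13.8 |
| Saturday's | 10.0 | 15.2 |

(standard deviation of a reading: 1 percentage point)

- percent here means starting material units held: one open dimer or side product counts as two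
- what is said of ring includes crystals
- crystals is a solid; its amount is given per volume of the solution
- steps under discussion: starting material -> ring; 2 starting material <-> open dimer; crystals <-> ring; starting material + ring -> side product
- the reaction counts as stopped when no species that holds the starting material changes by six tenths of a point or more over the second half of the time

1. why nothing more happens at 15 d, or that something still does (all of the starting material has reacted / it is still moving / forward and back rates have come level)
2. ring at 15 d, in percent of the starting material charged

Thursday's readings after the first gave c(ring) 10.6 mM on average, and Saturday's readings gave 14.6 mM. So c(ring) rose by a factor of 1.38 while the charge rose by a factor of 4.00.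

That looks like a ceiling. I took ring as made by first-order closure and eaten by the step starting material + ring -> side product, and I treated the open dimer as a passing store. Both rates carry c(starting material), so dividing them removes time and the integral closes:

c(ring) = a(1 − exp(−(charge + c(ring))/2a)),

where a is the closure constant over the side-product constant, a selectivity factor with the unit of a concentration.

Two extreme versions of this equation bracket the flask. With a very large, c(ring) equals the charge. With a huge charge, c(ring) stands at a. I took Saturday's run as close to that second version, so its readings gave the ring ceiling a = 14.9 mM, a value that carries their scatter.

At 0.050 M the ceiling over the charge is 29.8%, but in the equation a finite charge stops short of it. Iterating gave c(ring) 13.0 mM, so I committed to 26.2%. Ring stood level within the scatter in both runs from 1.67 d on, earlier than the 15 d asked, so I expected the first of the listed ends.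

The forecast said all of the starting material has reacted and 26.5%, by another route from mine: “first-order ring closure competing with second-order dimerisation”, trimmed for side product.

The simulation gave all of the starting material has reacted and ring 27.0%.

    starting material → ring (k = 0.110 h⁻¹)
    2 starting material ⇌ open dimer (K = 54.0 L mol⁻¹, k = 1.90 L mol⁻¹ h⁻¹)
    crystals ⇌ ring, rate k3*(cs3 - [ring]) while solid is left; crystals form when [ring] > cs3 (solubility = 18.0 mM, k = 1.30 h⁻¹)
    starting material + ring → side product (k = 7.10 L mol⁻¹ h⁻¹)

At 15.0 d the flask held side product 73.0% and open dimer 0%, and the dimer path changed ring by nothing. Its c(ring) of 13.5 mM stood below the 14.9 mM I had read for a. In the neighbour flask, the same but charged with 0.20 M of starting material, my read a over the charge gives 7.45%, and that flask ended with ring 7.74%.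

(All runs were computed with constants of no real substance, noise included.)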